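A closed, stirred vessel at constant volume and fixed temperature holds G, Z and the catalyst as charged, D. The way to read it is to count turnovers: L made, divided by D charged.

in all of them: D 18 mM

| charge | G | Z | remark | time |
|---|---|---|---|---|
| south | 0.14 M | 0.050 M | run made earlier |  |
| north-east | 1.1 M | 0.050 M | run made earlier |  |
| oak | 0.10 M | 0.0500 M |  | 10 h |
| ash | 0.20 M | 0.0500 M |  | 10 h |
| cedar | 0.40 M | 0.0500 M |  | 10 h |
| elm | 0.80 M | 0.0500 M |  | 10 h |

| run | time / h | L / % | Q / % | G / % |
|---|---|---|---|---|
| south | 0.333 | 0.7 | 0 | 99.4 |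
| south | 1.00 | 0.5 | 0.2 | 99.0 |
| south | 2.00 | 0.2 | 0.5 | 99.2 |
| south | 2.50 | 2.2 | 0 | 98.9 |
| south | 4.00 | 3.2 | 0 | 96.2 |
| south | 5.00 | 4.4 | 1.0 | 95.1 |
| north-east | 0.333 | 0 | 0.2 | 99.9 |
| north-east | 1.00 | 0.3 | 0 | 100.1 |
| north-east | 2.00 | 0.9 | 0.4 | 100.0 |
| north-east | 2.50 | 0.6 | 0 | 98.0 |
| north-east | 4.00 | 0.8 | 0 | 97.2 |
| north-east | 5.00 | 2.4 | 0.1 | 97.8 |

(standard deviation of a reading: 0.5 percentage points)

- the earlier runs were read with a standard deviation of 0.5 percentage points
- "hardly changes" means that all values lie within two and a half points (for a concentration: within two and a half percent of the largest)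

1. share of L in all that became L or Q for oak, ash, cedar, elm, in this order
2. how the row runs (rises, then falls / falls all the way / falls, then rises / rises all the way / hardly changes)

This reckoning takes each L to cost one Z, an assumption of its own. Z is then the limiting reagent, charged below G in the four new flasks, and the charge of Z over the charge of D, 2.78, is the turnover ceiling: the count that the Z charged can pay for.

At 5.00 h south reads 4.4% L, which is 6.16 mM or 0.342 turnovers, while north-east reads 2.4%, which is 26.4 mM or 1.47 turnovers. So G multiplied by 7.86 multiplies the count by 4.30, an apparent order in G of 0.706, read from two single readings with a scatter of 0.5 percentage points each. Up to 2.00 h neither run reads L beyond 0.9%, so the count is taken to climb in a straight line from that time. Carrying the order over from the nearer run gives oak 0.270 and elm 1.17 at 5.00 h. The straight line then gives oak 0.720 and elm 3.12 at 10 h.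

Elm's figure is the weak link, for it stands above the ceiling, so the line cannot hold that far. Reforged on the same assumption, elm's count is put at 2.78 or below, which is at most 6.25% of its G as L. Oak's estimate, at a quarter of the ceiling, is left on its line at about 13.0% of its G. The Q readings, none above 1.0%, give this reckoning no share of its own, so it commits to these two counts.

The forecast gave 95%, 95%, 95% and 95%, a row that hardly changes, on the ground that “Nothing here resolves any dependence on G”.

The flask gives 95.2%, 96.0%, 97.1% and 98.3% for oak, ash, cedar and elm, so the row rises all the way.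

    G + X ⇌ E (K = 150 M⁻¹, k = 9.30 × 10⁻⁴ M⁻¹ s⁻¹)
    E → J + L (k = 3.80 × 10⁻⁴ s⁻¹)
    Z + J ⇌ X (K = 26.0 M⁻¹, k = 0.410 M⁻¹ s⁻¹)
    D → J (k = 6.70 × 10⁻⁵ s⁻¹)
    Z + J + L → J + Q (k = 0.0150 M⁻² s⁻¹)

At 10 h elm holds L worth 2.49 turnovers, 89.6% of the ceiling, with 3.01% of its Z left and Q at 0.0987% of its G, whereas oak holds L worth 0.720, fewer than elm, with 56.2% of its Z left and Q at 0.647% of its G. At 100 h oak holds 0.0365% of its Z, and its L and Q, each Q counted as 2 Z, come to 99.9% of the ceiling.

The readings were computed from invented constants; the scatter is artificial.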